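Ring A is grown onto the A–B ether oxygen instead of being coupled to it. In ring A the ether carbon C1 lies between hydroxylated C2 and C6, with C4–OH opposite and C3/C5 unsubstituted. C6–C1–C2 therefore maps onto a malonate and C3–C4–C5 onto a 3-oxoglutarate. One alkoxide-mediated [3+3] Claisen–Dieckmann condensation forms C2–C3 and C5–C6, closes ring A and delivers the A–O–B ether with both flanking oxygens in place. The precursor is the ring B aryloxymalonate, made by O-alkylating an unhindered phenol. Rings C to H exploit the repeat B–C = D–E = F–G: one bromo aldehyde dimer is used twice, each formyl group acting as activator and latent phenol.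

Key step: step 4

Remark: the target has no stereocentre, so no SMILES carries a descriptor. Rings are lettered A to H from the 2,4,6-trihydroxyphenyl end. In rings B, D and F, C1 bears the oxygen to the preceding ring and C4 the oxygen to the next. In rings C, E and G these are C1 and C2.

Step 1
Reactants: 1 syringaldehyde (4-hydroxy-3,5-dimethoxybenzaldehyde)
Product: 2 4-(benzyloxy)-3,5-dimethoxybenzaldehyde
Conditions: BnBr (1.1 equiv), K2CO3, DMF, 50 °C
Reagents that add atoms: benzyl bromide, BrCc1ccccc1
Why: Williamson etherification of the only acidic OH should be clean, and benzyl is the one ether of the route that can later be removed without touching methyl or diaryl ethers.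

Step 2
Reactants: 2 4-(benzyloxy)-3,5-dimethoxybenzaldehyde
Product: 4 4-(benzyloxy)-3,5-dimethoxyphenol, via aryl formate 3 (not isolated)
Conditions: mCPBA (1.2 equiv), CH2Cl2, 0 °C to rt; aq. Na2SO3/NaHCO3 wash; crude 3, K2CO3 (0.2 equiv), MeOH, rt
Reagents that add atoms: 3-chloroperoxybenzoic acid (mCPBA), OOC(=O)c1cccc(Cl)c1
Why: In this Baeyer–Villiger oxidation the electron-rich trialkoxyaryl group migrates in preference to hydride, and base-catalysed methanolysis of the formate then frees the phenol.

Step 3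
Reactants: 4 4-(benzyloxy)-3,5-dimethoxyphenol; 5 dimethyl chloromalonate (dimethyl 2-chloropropanedioate)
Product: 6 dimethyl 2-[4-(benzyloxy)-3,5-dimethoxyphenoxy]malonate
Conditions: K2CO3 (1.5 equiv), acetone, reflux
Reagents that add atoms: none
Why: Williamson-type SN2 O-alkylation of a phenoxide with two free ortho positions is a standard entry to aryloxymalonates, and the chloride is preferred to the bromide because it is a far poorer positive-halogen donor toward an electron-rich phenoxide.

Step 4
Reactants: 6 dimethyl 2-[4-(benzyloxy)-3,5-dimethoxyphenoxy]malonate; 7 dimethyl 3-oxopentanedioate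
Product: 9 dimethyl 5-[4-(benzyloxy)-3,5-dimethoxyphenoxy]-2,4,6-trihydroxybenzene-1,3-dicarboxylate, via acyclic Claisen adduct 8 (not isolated)
Conditions: 6, NaOMe (3.2 equiv), MeOH–toluene, 65 °C; 7 (1.1 equiv) added slowly; MeOH distilled off to 105 °C; then 2 M HCl
Reagents that add atoms: none
Why: Proton transfer from the more acidic 7 to pre-formed sodio-6 pairs the oxoglutarate enolate with un-ionised 6, whose first ester is attacked at carbon (Claisen acylation) to give 8; the second CH2 of the oxoglutarate unit then attacks the remaining malonate ester (Dieckmann acylation), so that C2–C3 and C5–C6 of ring A form in one flask. Ring A closes 6-exo-trig at the ester carbonyl, and expulsion of methoxide leaves a cyclohexane-1,3,5-trione that tautomerises to the aromatic triol and is held as its sodium phenoxide, which pulls the reversible acylations forward. The closest known reaction type is the alkoxide-mediated condensation of malonic esters with 3-oxoglutaric esters to phloroglucinoldicarboxylates, and aryloxymalonates are known 1,3-bis-acylating agents under NaOMe in pyrimidinedione syntheses, so only the combination is new. No stereocentre is created, and since 6 and 7 each have a mirror plane through the central carbon, a single constitution results whichever ester reacts first. The selectivities needed are C- over O-acylation and cross- over self-condensation: a lactone formed through oxygen is reopened by methoxide whereas the phenoxide is not, the chelated sodium enolate favours attack through carbon, and slow addition keeps free 7 scarce next to 6.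

Step 5
Reactants: 9 dimethyl 5-[4-(benzyloxy)-3,5-dimethoxyphenoxy]-2,4,6-trihydroxybenzene-1,3-dicarboxylate
Product: 11 2-[4-(benzyloxy)-3,5-dimethoxyphenoxy]benzene-1,3,5-triol, via dicarboxylic acid 10 (not isolated)
Conditions: 2 M aq. KOH (degassed), 100 °C, Ar; then HCl to pH 2, 60 °C
Reagents that add atoms: none
Why: Saponification is followed by decarboxylation of a 2,4,6-trihydroxybenzoic-type acid, which loses CO2 readily through its beta-keto acid tautomer, while benzyl, methyl and diaryl ethers are inert to aqueous alkali and dilute acid.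

Step 6
Reactants: 11 2-[4-(benzyloxy)-3,5-dimethoxyphenoxy]benzene-1,3,5-triol
Product: 12 2-[4-(benzyloxy)-3,5-dimethoxyphenoxy]-1,3,5-trimethoxybenzene
Conditions: Me2SO4 (4.5 equiv), K2CO3, acetone, reflux, Ar
Reagents that add atoms: dimethyl sulfate, COS(=O)(=O)OC
Why: In this Williamson O-methylation the hard electrophile dimethyl sulfate with K2CO3 in acetone favours O- over C-methylation of the phloroglucinol nucleus.

Step 7
Reactants: 12 2-[4-(benzyloxy)-3,5-dimethoxyphenoxy]-1,3,5-trimethoxybenzene
Product: 13 2,6-dimethoxy-4-(2,4,6-trimethoxyphenoxy)phenol (AB phenol)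
Conditions: H2 (1 atm), 10% Pd/C, EtOAc–MeOH, rt
Reagents that add atoms: none
Why: Catalytic hydrogenolysis cleaves only the benzylic C–O bond and leaves aryl methyl and diaryl ethers intact.

Step 8
Reactants: 14 5-bromo-1,2,3-trimethoxybenzene
Product: 15 6-bromo-2,3,4-trimethoxybenzaldehyde
Conditions: Cl2CHOMe (1.3 equiv), TiCl4 (2 equiv), CH2Cl2, 0 °C; then ice/1 M HCl
Reagents that add atoms: dichloromethyl methyl ether, COC(Cl)Cl; water, O
Why: In this Rieche formylation the two free positions of 14 are equivalent and each is ortho to one outer methoxy group and para to the other, so only one aldehyde can form.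

Step 9
Reactants: 15 6-bromo-2,3,4-trimethoxybenzaldehyde; 16 4-bromo-2,6-dimethoxyphenol
Product: 17 6-(4-bromo-2,6-dimethoxyphenoxy)-2,3,4-trimethoxybenzaldehyde (dimer block)
Conditions: 15 (1.5 equiv), CuI (10 mol %), picolinic acid (20 mol %), K3PO4 (2 equiv), DMSO, 70 °C, Ar
Reagents that add atoms: none
Why: In this Ullmann diaryl ether coupling the bromide of 15 is activated by its ortho formyl group (electron withdrawal and chelation of copper), the bromide of 16 sits para to a phenoxide and is deactivated, and the excess of 15 at moderate temperature should keep the product bromide from competing.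

Step 10
Reactants: 13 AB phenol; 15 6-bromo-2,3,4-trimethoxybenzaldehyde
Product: 18 6-[2,6-dimethoxy-4-(2,4,6-trimethoxyphenoxy)phenoxy]-2,3,4-trimethoxybenzaldehyde (ABC aldehyde)
Conditions: 15 (1.3 equiv), CuI (10 mol %), picolinic acid (20 mol %), K3PO4 (2 equiv), DMSO, 85 °C, Ar
Reagents that add atoms: none
Why: This is the Ullmann diaryl ether coupling of step 9 without a second halide, joining a 2,6-dimethoxyphenoxide to a formyl-activated bromide that has one free ortho position.

Step 11
Reactants: 18 ABC aldehyde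
Product: 20 6-[2,6-dimethoxy-4-(2,4,6-trimethoxyphenoxy)phenoxy]-2,3,4-trimethoxyphenol (ABC phenol), via ABC formate 19 (not isolated)
Conditions: mCPBA (1.2 equiv), CH2Cl2, 0 °C; aq. Na2SO3/NaHCO3 wash; crude 19, K2CO3 (0.2 equiv), MeOH, rt, Ar
Reagents that add atoms: 3-chloroperoxybenzoic acid (mCPBA), OOC(=O)c1cccc(Cl)c1
Why: Baeyer–Villiger oxidation of a benzaldehyde with oxygen donors at both ortho positions and the para position gives aryl migration only, and destroying the peracid before methanolysis protects the electron-rich phenol.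

Step 12
Reactants: 20 ABC phenol; 17 dimer block
Product: 21 ABCDE aldehyde (17 with Br replaced by the aryloxy residue of 20; thirteen OMe, CHO on ring E C2)
Conditions: 17 (1.3 equiv), CuI (20 mol %), picolinic acid (40 mol %), K3PO4 (2 equiv), DMSO, 100 °C, Ar
Reagents that add atoms: none
Why: Ullmann diaryl ether coupling with picolinic acid-ligated copper is established for phenols substituted at both ortho positions, the bromide carbon of 17 has two ortho hydrogens, and the non-enolisable aldehyde tolerates K3PO4.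

Step 13
Reactants: 21 ABCDE aldehyde
Product: 23 ABCDE phenol (OH on ring E C2), via ABCDE formate 22 (not isolated)
Conditions: mCPBA (1.2 equiv), CH2Cl2, 0 °C; aq. Na2SO3/NaHCO3 wash; crude 22, K2CO3 (0.2 equiv), MeOH, rt, Ar
Reagents that add atoms: 3-chloroperoxybenzoic acid (mCPBA), OOC(=O)c1cccc(Cl)c1
Why: This Baeyer–Villiger oxidation and formate methanolysis act on the same local environment as in step 11, and the aldehyde should react faster than any methoxyarene ring at 0 °C.

Step 14
Reactants: 23 ABCDE phenol; 17 dimer block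
Product: 24 ABCDEFG aldehyde (17 with Br replaced by the aryloxy residue of 23; eighteen OMe, CHO on ring G C2)
Conditions: 17 (1.5 equiv), CuI (20 mol %), picolinic acid (40 mol %), K3PO4 (2 equiv), DMSO, 100 °C, Ar
Reagents that add atoms: none
Why: This Ullmann diaryl ether coupling has the same reacting termini as step 12, since the added rings lie remote from the phenoxide oxygen.

Step 15
Reactants: 24 ABCDEFG aldehyde
Product: 26 ABCDEFG phenol (OH on ring G C2), via ABCDEFG formate 25 (not isolated)
Conditions: mCPBA (1.2 equiv), CH2Cl2, 0 °C; aq. Na2SO3/NaHCO3 wash; crude 25, K2CO3 (0.2 equiv), MeOH, rt, Ar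
Reagents that add atoms: 3-chloroperoxybenzoic acid (mCPBA), OOC(=O)c1cccc(Cl)c1
Why: Baeyer–Villiger oxidation and formate methanolysis proceed as in steps 11 and 13.

Step 16
Reactants: 26 ABCDEFG phenol; 14 5-bromo-1,2,3-trimethoxybenzene
Product: 27 octamer henicosamethyl ether (target with all 21 OH as OMe)
Conditions: 14 (3 equiv), CuI (20 mol %), picolinic acid (40 mol %), K3PO4 (2 equiv), DMSO, 105 °C, Ar
Reagents that add atoms: none
Why: This Ullmann diaryl ether coupling follows steps 12 and 14, and the cheap, unhindered bromide can be used in large excess to drive conversion of the valuable phenol.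

Step 17
Reactants: 27 octamer henicosamethyl ether
Product: 28 target CNP0206369.0
Conditions: BBr3 (3 equiv per OMe), CH2Cl2, −78 °C to rt, Ar; MeOH quench, evaporation; Sephadex LH-20
Reagents that add atoms: none
Why: BBr3 cleaves aryl methyl ethers by bromide attack on the methyl carbon of the boron-complexed ether, diaryl ether bonds offer no sp3 carbon for that attack, and the methanol quench removes boron as volatile B(OMe)3 so the water-soluble polyphenol needs no extraction.

Compound list
1 | syringaldehyde | COc1cc(C=O)cc(OC)c1O | starting material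
2 | 4-(benzyloxy)-3,5-dimethoxybenzaldehyde | COc1cc(C=O)cc(OC)c1OCc1ccccc1 | intermediate
3 | 4-(benzyloxy)-3,5-dimethoxyphenyl formate (not isolated) | COc1cc(OC=O)cc(OC)c1OCc1ccccc1 | intermediate
4 | 4-(benzyloxy)-3,5-dimethoxyphenol | COc1cc(O)cc(OC)c1OCc1ccccc1 | intermediate
5 | dimethyl chloromalonate | COC(=O)C(Cl)C(=O)OC | starting material
6 | dimethyl 2-[4-(benzyloxy)-3,5-dimethoxyphenoxy]malonate | COC(=O)C(Oc1cc(OC)c(OCc2ccccc2)c(OC)c1)C(=O)OC | intermediate
7 | dimethyl 3-oxopentanedioate | COC(=O)CC(=O)CC(=O)OC | starting material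
8 | dimethyl 2-{2-[4-(benzyloxy)-3,5-dimethoxyphenoxy]-3-methoxy-3-oxopropanoyl}-3-oxopentanedioate (enolisable, no defined configuration; not isolated) | COC(=O)CC(=O)C(C(=O)OC)C(=O)C(Oc1cc(OC)c(OCc2ccccc2)c(OC)c1)C(=O)OC | intermediate
9 | dimethyl 5-[4-(benzyloxy)-3,5-dimethoxyphenoxy]-2,4,6-trihydroxybenzene-1,3-dicarboxylate | COC(=O)c1c(O)c(C(=O)OC)c(O)c(Oc2cc(OC)c(OCc3ccccc3)c(OC)c2)c1O | intermediate
10 | 5-[4-(benzyloxy)-3,5-dimethoxyphenoxy]-2,4,6-trihydroxybenzene-1,3-dicarboxylic acid (not isolated) | OC(=O)c1c(O)c(C(O)=O)c(O)c(Oc2cc(OC)c(OCc3ccccc3)c(OC)c2)c1O | intermediate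
11 | 2-[4-(benzyloxy)-3,5-dimethoxyphenoxy]benzene-1,3,5-triol | Oc1cc(O)c(Oc2cc(OC)c(OCc3ccccc3)c(OC)c2)c(O)c1 | intermediate
12 | 2-[4-(benzyloxy)-3,5-dimethoxyphenoxy]-1,3,5-trimethoxybenzene | COc1cc(OC)c(Oc2cc(OC)c(OCc3ccccc3)c(OC)c2)c(OC)c1 | intermediate
13 | 2,6-dimethoxy-4-(2,4,6-trimethoxyphenoxy)phenol (AB phenol) | COc1cc(OC)c(Oc2cc(OC)c(O)c(OC)c2)c(OC)c1 | intermediate
14 | 5-bromo-1,2,3-trimethoxybenzene | COc1cc(Br)cc(OC)c1OC | starting material
15 | 6-bromo-2,3,4-trimethoxybenzaldehyde | COc1cc(Br)c(C=O)c(OC)c1OC | intermediate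
16 | 4-bromo-2,6-dimethoxyphenol | COc1cc(Br)cc(OC)c1O | starting material
17 | 6-(4-bromo-2,6-dimethoxyphenoxy)-2,3,4-trimethoxybenzaldehyde (dimer block) | COc1cc(Br)cc(OC)c1Oc1cc(OC)c(OC)c(OC)c1C=O | intermediate
18 | ABC aldehyde | COc1cc(OC)c(Oc2cc(OC)c(Oc3cc(OC)c(OC)c(OC)c3C=O)c(OC)c2)c(OC)c1 | intermediate
19 | ABC formate (not isolated) | COc1cc(OC)c(Oc2cc(OC)c(Oc3cc(OC)c(OC)c(OC)c3OC=O)c(OC)c2)c(OC)c1 | intermediate
20 | ABC phenol | COc1cc(OC)c(Oc2cc(OC)c(Oc3cc(OC)c(OC)c(OC)c3O)c(OC)c2)c(OC)c1 | intermediate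
21 | ABCDE aldehyde | COc1cc(OC)c(Oc2cc(OC)c(Oc3cc(OC)c(OC)c(OC)c3Oc3cc(OC)c(Oc4cc(OC)c(OC)c(OC)c4C=O)c(OC)c3)c(OC)c2)c(OC)c1 | intermediate
22 | ABCDE formate (not isolated) | COc1cc(OC)c(Oc2cc(OC)c(Oc3cc(OC)c(OC)c(OC)c3Oc3cc(OC)c(Oc4cc(OC)c(OC)c(OC)c4OC=O)c(OC)c3)c(OC)c2)c(OC)c1 | intermediate
23 | ABCDE phenol | COc1cc(OC)c(Oc2cc(OC)c(Oc3cc(OC)c(OC)c(OC)c3Oc3cc(OC)c(Oc4cc(OC)c(OC)c(OC)c4O)c(OC)c3)c(OC)c2)c(OC)c1 | intermediate
24 | ABCDEFG aldehyde | COc1cc(OC)c(Oc2cc(OC)c(Oc3cc(OC)c(OC)c(OC)c3Oc3cc(OC)c(Oc4cc(OC)c(OC)c(OC)c4Oc4cc(OC)c(Oc5cc(OC)c(OC)c(OC)c5C=O)c(OC)c4)c(OC)c3)c(OC)c2)c(OC)c1 | intermediate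
25 | ABCDEFG formate (not isolated) | COc1cc(OC)c(Oc2cc(OC)c(Oc3cc(OC)c(OC)c(OC)c3Oc3cc(OC)c(Oc4cc(OC)c(OC)c(OC)c4Oc4cc(OC)c(Oc5cc(OC)c(OC)c(OC)c5OC=O)c(OC)c4)c(OC)c3)c(OC)c2)c(OC)c1 | intermediate
26 | ABCDEFG phenol | COc1cc(OC)c(Oc2cc(OC)c(Oc3cc(OC)c(OC)c(OC)c3Oc3cc(OC)c(Oc4cc(OC)c(OC)c(OC)c4Oc4cc(OC)c(Oc5cc(OC)c(OC)c(OC)c5O)c(OC)c4)c(OC)c3)c(OC)c2)c(OC)c1 | intermediate
27 | octamer henicosamethyl ether | COc1cc(OC)c(Oc2cc(OC)c(Oc3cc(OC)c(OC)c(OC)c3Oc3cc(OC)c(Oc4cc(OC)c(OC)c(OC)c4Oc4cc(OC)c(Oc5cc(OC)c(OC)c(OC)c5Oc5cc(OC)c(OC)c(OC)c5)c(OC)c4)c(OC)c3)c(OC)c2)c(OC)c1 | intermediate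
28 | CNP0206369.0 | Oc1cc(O)c(Oc2cc(O)c(Oc3cc(O)c(O)c(O)c3Oc3cc(O)c(Oc4cc(O)c(O)c(O)c4Oc4cc(O)c(Oc5cc(O)c(O)c(O)c5Oc5cc(O)c(O)c(O)c5)c(O)c4)c(O)c3)c(O)c2)c(O)c1 | target

Total steps: 17. Longest linear sequence: 15 (steps 1 to 7, then 10 to 17). Steps 8 and 9 form a short side branch whose products are each used more than once.

Steps most likely to fail

Step 4. Three processes may outrun the cross-acylation: self-condensation of the oxoglutarate enolate, ring closure through oxygen that is not reversed, and methoxide-induced loss of a methoxycarbonyl group from the malonate. The fallback gives up ring construction and makes the A–O–B bond by coupling. It sets out from 16, which is benzylated (BnBr, K2CO3, DMF) to 2-(benzyloxy)-5-bromo-1,3-dimethoxybenzene F1. Ullmann coupling of F1 with commercial 2,4,6-trimethoxyphenol (COc1cc(OC)c(O)c(OC)c1) under CuI, picolinic acid and K3PO4 in DMSO at 100 °C should give 12, where the route is rejoined.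

Step 14. C–O bond formation at copper may be slow. The phenoxide is flanked by a methoxy and a bulky aryloxy group, and the bromide is electron-rich and unactivated. Hydrodebromination and degradation of the formyl group on long heating may then compete. The fallback replaces the unactivated dimer by two formyl-activated monomers, at the cost of two more steps, and it does not need block 17.
- It sets out from 23, which is coupled (CuI, picolinic acid, K3PO4, DMSO, 85 °C) with commercial 4-bromo-2,6-dimethoxybenzaldehyde (COc1cc(Br)cc(OC)c1C=O). Its bromide lies para to the formyl group and between two hydrogens. This should give the ABCDEF aldehyde F2.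
- Baeyer–Villiger oxidation with mCPBA gives the ABCDEF formate F3, and catalytic K2CO3 in MeOH gives the ABCDEF phenol F4.
- Coupling of F4 with 15 under the conditions of step 10 comes back to the route at 24.

Step 17. Ether cleavage may stay incomplete when partly dealkylated boron aryloxides precipitate, and the free polyphenol may suffer air oxidation and losses during isolation. The fallback derivatises, purifies and then releases the phenols.
- It sets out from 27, and the crude residue of the BBr3 treatment is acetylated at once (Ac2O, pyridine, rt) to the octamer henicosaacetate F5.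
- F5 is stable to air and can be separated on silica gel from congeners that still carry methyl groups.
- Transesterification of F5 with HCl in MeOH under argon, followed by evaporation, comes back to the route at 28.

Further compounds
F1 | step 4 | 2-(benzyloxy)-5-bromo-1,3-dimethoxybenzene | COc1cc(Br)cc(OC)c1OCc1ccccc1
F2 | step 14 | ABCDEF aldehyde (CHO on ring F C4) | COc1cc(OC)c(Oc2cc(OC)c(Oc3cc(OC)c(OC)c(OC)c3Oc3cc(OC)c(Oc4cc(OC)c(OC)c(OC)c4Oc4cc(OC)c(C=O)c(OC)c4)c(OC)c3)c(OC)c2)c(OC)c1
F3 | step 14 | ABCDEF formate | COc1cc(OC)c(Oc2cc(OC)c(Oc3cc(OC)c(OC)c(OC)c3Oc3cc(OC)c(Oc4cc(OC)c(OC)c(OC)c4Oc4cc(OC)c(OC=O)c(OC)c4)c(OC)c3)c(OC)c2)c(OC)c1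
F4 | step 14 | ABCDEF phenol (OH on ring F C4) | COc1cc(OC)c(Oc2cc(OC)c(Oc3cc(OC)c(OC)c(OC)c3Oc3cc(OC)c(Oc4cc(OC)c(OC)c(OC)c4Oc4cc(OC)c(O)c(OC)c4)c(OC)c3)c(OC)c2)c(OC)c1
F5 | step 17 | octamer henicosaacetate | CC(=O)Oc1cc(OC(C)=O)c(Oc2cc(OC(C)=O)c(Oc3cc(OC(C)=O)c(OC(C)=O)c(OC(C)=O)c3Oc3cc(OC(C)=O)c(Oc4cc(OC(C)=O)c(OC(C)=O)c(OC(C)=O)c4Oc4cc(OC(C)=O)c(Oc5cc(OC(C)=O)c(OC(C)=O)c(OC(C)=O)c5Oc5cc(OC(C)=O)c(OC(C)=O)c(OC(C)=O)c5)c(OC(C)=O)c4)c(OC(C)=O)c3)c(OC(C)=O)c2)c(OC(C)=O)c1
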